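Assumption: the target SMILES has no stereocentre and no hindered axis (the molecule is achiral), so there is no enantiomer to select and all SMILES are written without stereodescriptors.

**Retrosynthetic overview**
1. Target ⇒ global hydrogenolysis of its tridecabenzyl ether ⇒ Ullmann C–O coupling at the B–O–C ether of a ring A–B aryl bromide with a ring C–D–E phenol.
2. A–B bromide: the most hindered ether (A–O–B) is made first as a simple phenol O-alkylation with diethyl chloromalonate. Ring A, the only ring formed de novo, is then built on that carbon by crossed Claisen condensation with diethyl acetonedicarboxylate plus Dieckmann closure, followed by decarboxylation.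
3. C–D–E phenol: rings D and E are added to a ring C phenol by two rounds of Ullmann coupling with one building block, 2,6-bis(benzyloxy)-4-bromobenzaldehyde, each followed by Baeyer–Villiger oxidation (CHO → OH).
4. Rings B, C, D and E are bought as benzaldehydes (5-bromovanillin, 3,4,5-trihydroxybenzaldehyde, 4-bromo-2,6-difluorobenzaldehyde); each formyl carbon is later excised as formate to leave a ring oxygen.
5. Order: ring B (bought) → ring A (built); ring C → D → E; then A–B + C–D–E and debenzylation.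

**Route**

Step 1
Reactants: 1 5-bromovanillin
Product: 2 3-bromo-4,5-dihydroxybenzaldehyde
Conditions: AlCl3, pyridine, CH2Cl2, reflux; then aq. HCl
Reagents that add atoms: none
Why: Lewis-acid O-demethylation (AlCl3/pyridine ether cleavage), in which chelation of aluminium by the neighbouring phenoxide activates the methoxy group for SN2 attack of pyridine on methyl while aldehyde and bromide are untouched.

Step 2
Reactants: 2 3-bromo-4,5-dihydroxybenzaldehyde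
Product: 3 3,4-bis(benzyloxy)-5-bromobenzaldehyde
Conditions: BnBr, K2CO3, DMF, 60 °C
Reagents that add atoms: benzyl bromide BrCc1ccccc1
Why: Williamson ether synthesis on both catechol oxygens; the aldehyde has no enolisable position and is inert.

Step 3
Reactants: 3 3,4-bis(benzyloxy)-5-bromobenzaldehyde
Product: 5 3,4-bis(benzyloxy)-5-bromophenol, via aryl formate 4 (not isolated)
Conditions: mCPBA, CH2Cl2, 0 °C → rt; then K2CO3 (cat.), MeOH, rt
Reagents that add atoms: mCPBA (3-chloroperoxybenzoic acid) OOC(=O)c1cccc(Cl)c1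
Why: Baeyer–Villiger oxidation with aryl migration favoured by the para benzyloxy group, then transesterification of the formate with methanol to free the phenol.

Step 4
Reactants: 5 3,4-bis(benzyloxy)-5-bromophenol; 6 diethyl chloromalonate
Product: 7 diethyl 2-[3,4-bis(benzyloxy)-5-bromophenoxy]propanedioate
Conditions: K2CO3, DMF, 60 °C
Reagents that add atoms: none
Why: SN2 O-alkylation (Williamson) of an unhindered phenoxide by an α-halomalonate, which sets the future A–O–B ether before ring A exists.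

Step 5
Reactants: 7 diethyl 2-[3,4-bis(benzyloxy)-5-bromophenoxy]propanedioate; 8 diethyl 3-oxopentanedioate (diethyl acetonedicarboxylate)
Product: 10 diethyl 5-[3,4-bis(benzyloxy)-5-bromophenoxy]-2,4,6-trihydroxybenzene-1,3-dicarboxylate, via acyclic Claisen adduct 9 (not isolated)
Conditions: NaH (3.3 equiv), THF then toluene, 0 → 100 °C; then 1 M HCl
Reagents that add atoms: none
Why: Intermolecular crossed Claisen condensation of the enolate of 8 on one ester of the aryloxymalonate, then Dieckmann condensation of the second methylene of 8 on the other ester, driven by aromatisation to the phloroglucinol trianion (the two enolisable stereocentres of 9 are uncontrolled and vanish).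

Step 6
Reactants: 10 diethyl 5-[3,4-bis(benzyloxy)-5-bromophenoxy]-2,4,6-trihydroxybenzene-1,3-dicarboxylate
Product: 13 2-[3,4-bis(benzyloxy)-5-bromophenoxy]benzene-1,3,5-triyl triacetate, via diacid 11 (not isolated), via triol 12 (not isolated)
Conditions: KOH, H2O/EtOH, reflux (Ar); HCl to pH 2, 70 °C; then Ac2O, pyridine, DMAP (cat.), rt
Reagents that add atoms: acetic anhydride CC(=O)OC(C)=O
Why: Ester saponification, then decarboxylation of the phloroglucinol carboxylic acids through their β-keto-acid tautomers, and O-acetylation to trap the air-sensitive triol as a stable triacetate.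

Step 7
Reactants: 13 2-[3,4-bis(benzyloxy)-5-bromophenoxy]benzene-1,3,5-triyl triacetate
Product: 14 1,3,5-tris(benzyloxy)-2-[3,4-bis(benzyloxy)-5-bromophenoxy]benzene
Conditions: BnCl, NaH, H2O (3 equiv, slow addition), DMF, 0 °C → rt
Reagents that add atoms: benzyl chloride ClCc1ccccc1
Why: In situ deacetylation and Williamson benzylation, in which slow release of one phenoxide at a time in the presence of excess BnCl suppresses the C-benzylation typical of phloroglucinol polyanions.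

Step 8
Reactants: 15 4-bromo-2,6-difluorobenzaldehyde
Product: 16 2,6-bis(benzyloxy)-4-bromobenzaldehyde
Conditions: BnOH, NaH, THF/DMF, 0 → 45 °C
Reagents that add atoms: benzyl alcohol OCc1ccccc1
Why: Double nucleophilic aromatic substitution (SNAr) of the two fluorides ortho to the formyl group, which are far better leaving groups than the para bromide.

Step 9
Reactants: 17 3,4,5-trihydroxybenzaldehyde
Product: 18 3,4,5-tris(benzyloxy)benzaldehyde
Conditions: BnBr, K2CO3, DMF, 60 °C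
Reagents that add atoms: benzyl bromide BrCc1ccccc1
Why: Threefold Williamson ether synthesis on a non-enolisable aldehyde.

Step 10
Reactants: 18 3,4,5-tris(benzyloxy)benzaldehyde
Product: 20 3,4,5-tris(benzyloxy)phenol, via aryl formate 19 (not isolated)
Conditions: mCPBA, CH2Cl2, 0 °C → rt; then K2CO3 (cat.), MeOH, rt
Reagents that add atoms: mCPBA (3-chloroperoxybenzoic acid) OOC(=O)c1cccc(Cl)c1
Why: Baeyer–Villiger oxidation (aryl migration assisted by the para benzyloxy group), then methanolysis of the formate.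

Step 11
Reactants: 20 3,4,5-tris(benzyloxy)phenol
Product: 22 2,3,4-tris(benzyloxy)-6-hydroxybenzaldehyde, via salicyl alcohol 21 (not isolated)
Conditions: MgCl2, Et3N, (CH2O)n, MeCN, reflux; then 1 M HCl
Reagents that add atoms: paraformaldehyde (formaldehyde) C=O
Why: Magnesium-mediated ortho-formylation (Casnati–Skattebøl), in which the magnesium phenoxide delivers formaldehyde only ortho to oxygen (both ortho sites are equivalent) and a second formaldehyde oxidises the salicyl alcohol by hydride transfer.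

Step 12
Reactants: 22 2,3,4-tris(benzyloxy)-6-hydroxybenzaldehyde
Product: 23 2,3,4-tris(benzyloxy)-6-(methoxymethoxy)benzaldehyde
Conditions: MOMCl, i-Pr2NEt, CH2Cl2, 0 °C → rt
Reagents that add atoms: chloromethyl methyl ether COCCl
Why: O-alkylation to a MOM acetal, which masks the oxygen that will later carry ring B and survives base, peracid and copper catalysis.

Step 13
Reactants: 23 2,3,4-tris(benzyloxy)-6-(methoxymethoxy)benzaldehyde
Product: 25 2,3,4-tris(benzyloxy)-6-(methoxymethoxy)phenol, via aryl formate 24 (not isolated)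
Conditions: mCPBA, CH2Cl2, 0 °C; Na2S2O3 wash; then K2CO3 (cat.), MeOH, rt
Reagents that add atoms: mCPBA (3-chloroperoxybenzoic acid) OOC(=O)c1cccc(Cl)c1
Why: Baeyer–Villiger oxidation of a very electron-rich di-ortho-alkoxy benzaldehyde, then formate methanolysis, which unveils the ring C oxygen that will carry ring D.

Step 14
Reactants: 25 2,3,4-tris(benzyloxy)-6-(methoxymethoxy)phenol; 16 2,6-bis(benzyloxy)-4-bromobenzaldehyde
Product: 26 2,6-bis(benzyloxy)-4-[2,3,4-tris(benzyloxy)-6-(methoxymethoxy)phenoxy]benzaldehyde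
Conditions: CuI (10 mol %), picolinic acid (20 mol %), K3PO4, DMSO, 90 °C, Ar
Reagents that add atoms: none
Why: Ullmann diaryl ether coupling in which the hindered partner is the phenoxide and the bromide is unhindered and activated by the para formyl group.

Step 15
Reactants: 26 2,6-bis(benzyloxy)-4-[2,3,4-tris(benzyloxy)-6-(methoxymethoxy)phenoxy]benzaldehyde
Product: 28 2,6-bis(benzyloxy)-4-[2,3,4-tris(benzyloxy)-6-(methoxymethoxy)phenoxy]phenol, via aryl formate 27 (not isolated)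
Conditions: mCPBA, CH2Cl2, 0 °C; Na2S2O3 wash; then K2CO3 (cat.), MeOH, rt
Reagents that add atoms: mCPBA (3-chloroperoxybenzoic acid) OOC(=O)c1cccc(Cl)c1
Why: Baeyer–Villiger oxidation, then methanolysis, turning the ring D formyl carbon into the oxygen that will carry ring E.

Step 16
Reactants: 28 2,6-bis(benzyloxy)-4-[2,3,4-tris(benzyloxy)-6-(methoxymethoxy)phenoxy]phenol; 16 2,6-bis(benzyloxy)-4-bromobenzaldehyde
Product: 29 2,6-bis(benzyloxy)-4-{2,6-bis(benzyloxy)-4-[2,3,4-tris(benzyloxy)-6-(methoxymethoxy)phenoxy]phenoxy}benzaldehyde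
Conditions: CuI (10 mol %), picolinic acid (20 mol %), K3PO4, DMSO, 90 °C, Ar
Reagents that add atoms: none
Why: Second Ullmann diaryl ether coupling of a 2,6-dialkoxyphenoxide with the same formyl-activated, unhindered bromide.

Step 17
Reactants: 29 2,6-bis(benzyloxy)-4-{2,6-bis(benzyloxy)-4-[2,3,4-tris(benzyloxy)-6-(methoxymethoxy)phenoxy]phenoxy}benzaldehyde
Product: 31 2,6-bis(benzyloxy)-4-{2,6-bis(benzyloxy)-4-[2,3,4-tris(benzyloxy)-6-(methoxymethoxy)phenoxy]phenoxy}phenol, via aryl formate 30 (not isolated)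
Conditions: mCPBA, CH2Cl2, 0 °C; Na2S2O3 wash; then K2CO3 (cat.), MeOH, rt
Reagents that add atoms: mCPBA (3-chloroperoxybenzoic acid) OOC(=O)c1cccc(Cl)c1
Why: Baeyer–Villiger oxidation, then methanolysis, installing the central oxygen of ring E.

Step 18
Reactants: 31 2,6-bis(benzyloxy)-4-{2,6-bis(benzyloxy)-4-[2,3,4-tris(benzyloxy)-6-(methoxymethoxy)phenoxy]phenoxy}phenol
Product: 32 1,2,3-tris(benzyloxy)-5-{2,6-bis(benzyloxy)-4-[2,3,4-tris(benzyloxy)-6-(methoxymethoxy)phenoxy]phenoxy}benzene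
Conditions: BnBr, K2CO3, DMF, 60 °C
Reagents that add atoms: benzyl bromide BrCc1ccccc1
Why: Williamson ether synthesis, which caps the last free phenol of ring E.

Step 19
Reactants: 32 1,2,3-tris(benzyloxy)-5-{2,6-bis(benzyloxy)-4-[2,3,4-tris(benzyloxy)-6-(methoxymethoxy)phenoxy]phenoxy}benzene
Product: 33 3,4,5-tris(benzyloxy)-2-{3,5-bis(benzyloxy)-4-[3,4,5-tris(benzyloxy)phenoxy]phenoxy}phenol
Conditions: HCl (cat.), MeOH/THF, 45 °C
Reagents that add atoms: none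
Why: Acid-catalysed acetal exchange (MOM cleavage) in excess methanol, which traps the formaldehyde unit as its dimethyl acetal and leaves benzyl and diaryl ethers intact.

Step 20
Reactants: 33 3,4,5-tris(benzyloxy)-2-{3,5-bis(benzyloxy)-4-[3,4,5-tris(benzyloxy)phenoxy]phenoxy}phenol; 14 1,3,5-tris(benzyloxy)-2-[3,4-bis(benzyloxy)-5-bromophenoxy]benzene
Product: 34 1,3,5-tris(benzyloxy)-2-[3,4-bis(benzyloxy)-5-(3,4,5-tris(benzyloxy)-2-{3,5-bis(benzyloxy)-4-[3,4,5-tris(benzyloxy)phenoxy]phenoxy}phenoxy)phenoxy]benzene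
Conditions: CuI (20 mol %), N,N-dimethylglycine (40 mol %), Cs2CO3, dioxane, 105 °C, Ar
Reagents that add atoms: none
Why: Ullmann diaryl ether coupling of a phenol with one ortho substituent and a 2-alkoxyaryl bromide whose bromine receives no para donation, a pairing typical of phlorotannin ether syntheses.

Step 21
Reactants: 34 tridecabenzyl ether of the target
Product: 35 2-[3,4-dihydroxy-5-(3,4,5-trihydroxy-2-{3,5-dihydroxy-4-[3,4,5-trihydroxyphenoxy]phenoxy}phenoxy)phenoxy]benzene-1,3,5-triol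
Conditions: H2 (1 atm), Pd/C (10 % Pd), THF/MeOH, rt; filtration under Ar
Reagents that add atoms: none
Why: Catalytic hydrogenolysis of all thirteen benzyl ethers under neutral conditions that leave diaryl ethers untouched and spare the oxidation-prone polyphenol acid or base.

**Compound list**
1 | 5-bromovanillin (3-bromo-4-hydroxy-5-methoxybenzaldehyde) | COc1cc(C=O)cc(Br)c1O | starting material
2 | 3-bromo-4,5-dihydroxybenzaldehyde | O=Cc1cc(O)c(O)c(Br)c1 | intermediate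
3 | 3,4-bis(benzyloxy)-5-bromobenzaldehyde | O=Cc1cc(OCc2ccccc2)c(OCc2ccccc2)c(Br)c1 | intermediate
4 | 3,4-bis(benzyloxy)-5-bromophenyl formate | O=COc1cc(OCc2ccccc2)c(OCc2ccccc2)c(Br)c1 | intermediate (not isolated)
5 | 3,4-bis(benzyloxy)-5-bromophenol | Oc1cc(OCc2ccccc2)c(OCc2ccccc2)c(Br)c1 | intermediate
6 | diethyl chloromalonate (diethyl 2-chloropropanedioate) | CCOC(=O)C(Cl)C(=O)OCC | starting material
7 | diethyl 2-[3,4-bis(benzyloxy)-5-bromophenoxy]propanedioate | CCOC(=O)C(Oc1cc(OCc2ccccc2)c(OCc2ccccc2)c(Br)c1)C(=O)OCC | intermediate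
8 | diethyl 3-oxopentanedioate (diethyl acetonedicarboxylate) | CCOC(=O)CC(=O)CC(=O)OCC | starting material
9 | diethyl 2-{2-[3,4-bis(benzyloxy)-5-bromophenoxy]-3-ethoxy-3-oxopropanoyl}-3-oxopentanedioate (enolisable diastereomer mixture) | CCOC(=O)CC(=O)C(C(=O)OCC)C(=O)C(Oc1cc(OCc2ccccc2)c(OCc2ccccc2)c(Br)c1)C(=O)OCC | intermediate (not isolated)
10 | diethyl 5-[3,4-bis(benzyloxy)-5-bromophenoxy]-2,4,6-trihydroxybenzene-1,3-dicarboxylate | CCOC(=O)c1c(O)c(C(=O)OCC)c(O)c(Oc2cc(OCc3ccccc3)c(OCc3ccccc3)c(Br)c2)c1O | intermediate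
11 | 5-[3,4-bis(benzyloxy)-5-bromophenoxy]-2,4,6-trihydroxybenzene-1,3-dicarboxylic acid | OC(=O)c1c(O)c(C(O)=O)c(O)c(Oc2cc(OCc3ccccc3)c(OCc3ccccc3)c(Br)c2)c1O | intermediate (not isolated)
12 | 2-[3,4-bis(benzyloxy)-5-bromophenoxy]benzene-1,3,5-triol | Oc1cc(O)c(Oc2cc(OCc3ccccc3)c(OCc3ccccc3)c(Br)c2)c(O)c1 | intermediate (not isolated)
13 | 2-[3,4-bis(benzyloxy)-5-bromophenoxy]benzene-1,3,5-triyl triacetate | CC(=O)Oc1cc(OC(C)=O)c(Oc2cc(OCc3ccccc3)c(OCc3ccccc3)c(Br)c2)c(OC(C)=O)c1 | intermediate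
14 | 1,3,5-tris(benzyloxy)-2-[3,4-bis(benzyloxy)-5-bromophenoxy]benzene | Brc1cc(Oc2c(OCc3ccccc3)cc(OCc3ccccc3)cc2OCc2ccccc2)cc(OCc2ccccc2)c1OCc1ccccc1 | intermediate
15 | 4-bromo-2,6-difluorobenzaldehyde | O=Cc1c(F)cc(Br)cc1F | starting material
16 | 2,6-bis(benzyloxy)-4-bromobenzaldehyde | O=Cc1c(OCc2ccccc2)cc(Br)cc1OCc1ccccc1 | intermediate
17 | 3,4,5-trihydroxybenzaldehyde | O=Cc1cc(O)c(O)c(O)c1 | starting material
18 | 3,4,5-tris(benzyloxy)benzaldehyde | O=Cc1cc(OCc2ccccc2)c(OCc2ccccc2)c(OCc2ccccc2)c1 | intermediate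
19 | 3,4,5-tris(benzyloxy)phenyl formate | O=COc1cc(OCc2ccccc2)c(OCc2ccccc2)c(OCc2ccccc2)c1 | intermediate (not isolated)
20 | 3,4,5-tris(benzyloxy)phenol | Oc1cc(OCc2ccccc2)c(OCc2ccccc2)c(OCc2ccccc2)c1 | intermediate
21 | 3,4,5-tris(benzyloxy)-2-(hydroxymethyl)phenol | OCc1c(O)cc(OCc2ccccc2)c(OCc2ccccc2)c1OCc1ccccc1 | intermediate (not isolated)
22 | 2,3,4-tris(benzyloxy)-6-hydroxybenzaldehyde | O=Cc1c(O)cc(OCc2ccccc2)c(OCc2ccccc2)c1OCc1ccccc1 | intermediate
23 | 2,3,4-tris(benzyloxy)-6-(methoxymethoxy)benzaldehyde | COCOc1cc(OCc2ccccc2)c(OCc2ccccc2)c(OCc2ccccc2)c1C=O | intermediate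
24 | 2,3,4-tris(benzyloxy)-6-(methoxymethoxy)phenyl formate | COCOc1cc(OCc2ccccc2)c(OCc2ccccc2)c(OCc2ccccc2)c1OC=O | intermediate (not isolated)
25 | 2,3,4-tris(benzyloxy)-6-(methoxymethoxy)phenol | COCOc1cc(OCc2ccccc2)c(OCc2ccccc2)c(OCc2ccccc2)c1O | intermediate
26 | 2,6-bis(benzyloxy)-4-[2,3,4-tris(benzyloxy)-6-(methoxymethoxy)phenoxy]benzaldehyde | COCOc1cc(OCc2ccccc2)c(OCc2ccccc2)c(OCc2ccccc2)c1Oc1cc(OCc2ccccc2)c(C=O)c(OCc2ccccc2)c1 | intermediate
27 | 2,6-bis(benzyloxy)-4-[2,3,4-tris(benzyloxy)-6-(methoxymethoxy)phenoxy]phenyl formate | COCOc1cc(OCc2ccccc2)c(OCc2ccccc2)c(OCc2ccccc2)c1Oc1cc(OCc2ccccc2)c(OC=O)c(OCc2ccccc2)c1 | intermediate (not isolated)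
28 | 2,6-bis(benzyloxy)-4-[2,3,4-tris(benzyloxy)-6-(methoxymethoxy)phenoxy]phenol | COCOc1cc(OCc2ccccc2)c(OCc2ccccc2)c(OCc2ccccc2)c1Oc1cc(OCc2ccccc2)c(O)c(OCc2ccccc2)c1 | intermediate
29 | 2,6-bis(benzyloxy)-4-{2,6-bis(benzyloxy)-4-[2,3,4-tris(benzyloxy)-6-(methoxymethoxy)phenoxy]phenoxy}benzaldehyde | COCOc1cc(OCc2ccccc2)c(OCc2ccccc2)c(OCc2ccccc2)c1Oc1cc(OCc2ccccc2)c(Oc2cc(OCc3ccccc3)c(C=O)c(OCc3ccccc3)c2)c(OCc2ccccc2)c1 | intermediate
30 | 2,6-bis(benzyloxy)-4-{2,6-bis(benzyloxy)-4-[2,3,4-tris(benzyloxy)-6-(methoxymethoxy)phenoxy]phenoxy}phenyl formate | COCOc1cc(OCc2ccccc2)c(OCc2ccccc2)c(OCc2ccccc2)c1Oc1cc(OCc2ccccc2)c(Oc2cc(OCc3ccccc3)c(OC=O)c(OCc3ccccc3)c2)c(OCc2ccccc2)c1 | intermediate (not isolated)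
31 | 2,6-bis(benzyloxy)-4-{2,6-bis(benzyloxy)-4-[2,3,4-tris(benzyloxy)-6-(methoxymethoxy)phenoxy]phenoxy}phenol | COCOc1cc(OCc2ccccc2)c(OCc2ccccc2)c(OCc2ccccc2)c1Oc1cc(OCc2ccccc2)c(Oc2cc(OCc3ccccc3)c(O)c(OCc3ccccc3)c2)c(OCc2ccccc2)c1 | intermediate
32 | 1,2,3-tris(benzyloxy)-5-{2,6-bis(benzyloxy)-4-[2,3,4-tris(benzyloxy)-6-(methoxymethoxy)phenoxy]phenoxy}benzene | COCOc1cc(OCc2ccccc2)c(OCc2ccccc2)c(OCc2ccccc2)c1Oc1cc(OCc2ccccc2)c(Oc2cc(OCc3ccccc3)c(OCc3ccccc3)c(OCc3ccccc3)c2)c(OCc2ccccc2)c1 | intermediate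
33 | 3,4,5-tris(benzyloxy)-2-{3,5-bis(benzyloxy)-4-[3,4,5-tris(benzyloxy)phenoxy]phenoxy}phenol | Oc1cc(OCc2ccccc2)c(OCc2ccccc2)c(OCc2ccccc2)c1Oc1cc(OCc2ccccc2)c(Oc2cc(OCc3ccccc3)c(OCc3ccccc3)c(OCc3ccccc3)c2)c(OCc2ccccc2)c1 | intermediate
34 | 1,3,5-tris(benzyloxy)-2-[3,4-bis(benzyloxy)-5-(3,4,5-tris(benzyloxy)-2-{3,5-bis(benzyloxy)-4-[3,4,5-tris(benzyloxy)phenoxy]phenoxy}phenoxy)phenoxy]benzene (tridecabenzyl ether of the target) | c1ccccc1COc1cc(OCc5ccccc5)c(Oc2cc(OCc5ccccc5)c(OCc5ccccc5)c(Oc3cc(OCc5ccccc5)c(OCc5ccccc5)c(OCc5ccccc5)c3Oc3cc(OCc5ccccc5)c(Oc4cc(OCc5ccccc5)c(OCc5ccccc5)c(OCc5ccccc5)c4)c(OCc5ccccc5)c3)c2)c(OCc5ccccc5)c1 | intermediate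
35 | 2-[3,4-dihydroxy-5-(3,4,5-trihydroxy-2-{3,5-dihydroxy-4-[3,4,5-trihydroxyphenoxy]phenoxy}phenoxy)phenoxy]benzene-1,3,5-triol (CNP0228612.0) | Oc1cc(O)c(Oc2cc(O)c(O)c(Oc3cc(O)c(O)c(O)c3Oc3cc(O)c(Oc4cc(O)c(O)c(O)c4)c(O)c3)c2)c(O)c1 | target

**Step count and risks**

Total: 21 steps. Longest linear sequence: 13 steps (steps 9–21, from 17 to 35). The A–B branch (steps 1–7) and the building block 16 (step 8) are made in parallel.

Most likely to fail:

Step 5 (crossed Claisen/Dieckmann construction of ring A). It has no close precedent with an aryloxymalonate as bis-electrophile. Self-condensation of 8, unproductive deprotonation of 7 and lactonisation to a pyranone can all compete, although only the carbocycle is an aromatic sink. Fallback: make the two C–C bonds one after the other. It sets out from 7. Half-saponification (KOH 1.0 equiv, EtOH, 0 °C; then H3O+) gives racemic 2-[3,4-bis(benzyloxy)-5-bromophenoxy]-3-ethoxy-3-oxopropanoic acid F1. Oxalyl chloride with DMF (cat.) in CH2Cl2 gives racemic ethyl 2-[3,4-bis(benzyloxy)-5-bromophenoxy]-3-chloro-3-oxopropanoate F2. This acid chloride C-acylates the magnesium enolate of 8 (MgCl2, Et3N, MeCN, 0 °C) to give 9, which is isolated this time. NaOEt in EtOH at reflux then closes 9 by Dieckmann condensation, and the fallback is back on the route at 10.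

Step 20 (Ullmann union of the two large fragments 33 and 14). Both partners are bulky and electron-rich, and the bromide carries no activating group. Fallback: build ring A last on the tetramer instead of coupling two large pieces. It sets out from 33 and returns at 35. Below, ArO stands for the aryloxy group of 33.
- Ullmann coupling of 33 with the small, formyl-bearing bromide 3 used in excess (CuI, picolinic acid, K3PO4, DMSO, 90 °C) gives 3,4-bis(benzyloxy)-5-(ArO)benzaldehyde F3.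
- mCPBA gives 3,4-bis(benzyloxy)-5-(ArO)phenyl formate F4, and K2CO3/MeOH gives 3,4-bis(benzyloxy)-5-(ArO)phenol F5.
- Alkylation with 6 (K2CO3, DMF) gives diethyl 2-[3,4-bis(benzyloxy)-5-(ArO)phenoxy]propanedioate F6.
- NaH and 8 give, through the acyclic Claisen adduct diethyl 2-{2-[3,4-bis(benzyloxy)-5-(ArO)phenoxy]-3-ethoxy-3-oxopropanoyl}-3-oxopentanedioate F7, the ring A diester diethyl 5-[3,4-bis(benzyloxy)-5-(ArO)phenoxy]-2,4,6-trihydroxybenzene-1,3-dicarboxylate F8.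
- KOH, then HCl at 70 °C, gives through 5-[3,4-bis(benzyloxy)-5-(ArO)phenoxy]-2,4,6-trihydroxybenzene-1,3-dicarboxylic acid F9 the decabenzyl triol 2-[3,4-bis(benzyloxy)-5-(ArO)phenoxy]benzene-1,3,5-triol F10.
- H2 over Pd/C removes the ten benzyl groups and the fallback rejoins the route at 35; ring A never needs protection on this path.

Step 14 (first Ullmann coupling of the di-ortho-substituted, oxidation-prone pentaoxygenated phenol 25 at 90 °C). Fallback: replace the hot halide coupling by a room-temperature oxidative coupling of an aryl boron reagent. It sets out from 16 and returns at 26. Miyaura borylation of 16 (B2pin2, Pd(dppf)Cl2, KOAc, dioxane, 85 °C) gives 2,6-bis(benzyloxy)-4-(4,4,5,5-tetramethyl-1,3,2-dioxaborolan-2-yl)benzaldehyde F11. NaIO4/NH4OAc in acetone/water frees [3,5-bis(benzyloxy)-4-formylphenyl]boronic acid F12. F12 arylates phenol 25 under Chan–Lam–Evans conditions (Cu(OAc)2, pyridine, 4 Å sieves, CH2Cl2, air, rt) and the fallback is back on the route at 26. The same boronic acid would serve for step 16.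

**Further compounds**
F1 | step 5 | 2-[3,4-bis(benzyloxy)-5-bromophenoxy]-3-ethoxy-3-oxopropanoic acid (racemic) | CCOC(=O)C(Oc1cc(OCc2ccccc2)c(OCc2ccccc2)c(Br)c1)C(=O)O
F2 | step 5 | ethyl 2-[3,4-bis(benzyloxy)-5-bromophenoxy]-3-chloro-3-oxopropanoate (racemic) | CCOC(=O)C(Oc1cc(OCc2ccccc2)c(OCc2ccccc2)c(Br)c1)C(Cl)=O
F3 | step 20 | 3,4-bis(benzyloxy)-5-(3,4,5-tris(benzyloxy)-2-{3,5-bis(benzyloxy)-4-[3,4,5-tris(benzyloxy)phenoxy]phenoxy}phenoxy)benzaldehyde | O=Cc2cc(OCc6ccccc6)c(OCc6ccccc6)c(Oc3cc(OCc6ccccc6)c(OCc6ccccc6)c(OCc6ccccc6)c3Oc4cc(OCc6ccccc6)c(Oc5cc(OCc6ccccc6)c(OCc6ccccc6)c(OCc6ccccc6)c5)c(OCc6ccccc6)c4)c2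
F4 | step 20 | 3,4-bis(benzyloxy)-5-(3,4,5-tris(benzyloxy)-2-{3,5-bis(benzyloxy)-4-[3,4,5-tris(benzyloxy)phenoxy]phenoxy}phenoxy)phenyl formate | O=COc2cc(OCc6ccccc6)c(OCc6ccccc6)c(Oc3cc(OCc6ccccc6)c(OCc6ccccc6)c(OCc6ccccc6)c3Oc4cc(OCc6ccccc6)c(Oc5cc(OCc6ccccc6)c(OCc6ccccc6)c(OCc6ccccc6)c5)c(OCc6ccccc6)c4)c2
F5 | step 20 | 3,4-bis(benzyloxy)-5-(3,4,5-tris(benzyloxy)-2-{3,5-bis(benzyloxy)-4-[3,4,5-tris(benzyloxy)phenoxy]phenoxy}phenoxy)phenol | Oc2cc(OCc6ccccc6)c(OCc6ccccc6)c(Oc3cc(OCc6ccccc6)c(OCc6ccccc6)c(OCc6ccccc6)c3Oc4cc(OCc6ccccc6)c(Oc5cc(OCc6ccccc6)c(OCc6ccccc6)c(OCc6ccccc6)c5)c(OCc6ccccc6)c4)c2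
F6 | step 20 | diethyl 2-[3,4-bis(benzyloxy)-5-(3,4,5-tris(benzyloxy)-2-{3,5-bis(benzyloxy)-4-[3,4,5-tris(benzyloxy)phenoxy]phenoxy}phenoxy)phenoxy]propanedioate | CCOC(=O)C(C(=O)OCC)Oc2cc(OCc6ccccc6)c(OCc6ccccc6)c(Oc3cc(OCc6ccccc6)c(OCc6ccccc6)c(OCc6ccccc6)c3Oc4cc(OCc6ccccc6)c(Oc5cc(OCc6ccccc6)c(OCc6ccccc6)c(OCc6ccccc6)c5)c(OCc6ccccc6)c4)c2
F7 | step 20 | diethyl 2-{2-[3,4-bis(benzyloxy)-5-(3,4,5-tris(benzyloxy)-2-{3,5-bis(benzyloxy)-4-[3,4,5-tris(benzyloxy)phenoxy]phenoxy}phenoxy)phenoxy]-3-ethoxy-3-oxopropanoyl}-3-oxopentanedioate (not isolated) | CCOC(=O)CC(=O)C(C(=O)OCC)C(=O)C(C(=O)OCC)Oc2cc(OCc6ccccc6)c(OCc6ccccc6)c(Oc3cc(OCc6ccccc6)c(OCc6ccccc6)c(OCc6ccccc6)c3Oc4cc(OCc6ccccc6)c(Oc5cc(OCc6ccccc6)c(OCc6ccccc6)c(OCc6ccccc6)c5)c(OCc6ccccc6)c4)c2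
F8 | step 20 | diethyl 5-[3,4-bis(benzyloxy)-5-(3,4,5-tris(benzyloxy)-2-{3,5-bis(benzyloxy)-4-[3,4,5-tris(benzyloxy)phenoxy]phenoxy}phenoxy)phenoxy]-2,4,6-trihydroxybenzene-1,3-dicarboxylate | CCOC(=O)c1c(O)c(C(=O)OCC)c(O)c(Oc2cc(OCc6ccccc6)c(OCc6ccccc6)c(Oc3cc(OCc6ccccc6)c(OCc6ccccc6)c(OCc6ccccc6)c3Oc4cc(OCc6ccccc6)c(Oc5cc(OCc6ccccc6)c(OCc6ccccc6)c(OCc6ccccc6)c5)c(OCc6ccccc6)c4)c2)c1O
F9 | step 20 | 5-[3,4-bis(benzyloxy)-5-(3,4,5-tris(benzyloxy)-2-{3,5-bis(benzyloxy)-4-[3,4,5-tris(benzyloxy)phenoxy]phenoxy}phenoxy)phenoxy]-2,4,6-trihydroxybenzene-1,3-dicarboxylic acid (not isolated) | OC(=O)c1c(O)c(C(O)=O)c(O)c(Oc2cc(OCc6ccccc6)c(OCc6ccccc6)c(Oc3cc(OCc6ccccc6)c(OCc6ccccc6)c(OCc6ccccc6)c3Oc4cc(OCc6ccccc6)c(Oc5cc(OCc6ccccc6)c(OCc6ccccc6)c(OCc6ccccc6)c5)c(OCc6ccccc6)c4)c2)c1O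
F10 | step 20 | 2-[3,4-bis(benzyloxy)-5-(3,4,5-tris(benzyloxy)-2-{3,5-bis(benzyloxy)-4-[3,4,5-tris(benzyloxy)phenoxy]phenoxy}phenoxy)phenoxy]benzene-1,3,5-triol | Oc1cc(O)c(Oc2cc(OCc6ccccc6)c(OCc6ccccc6)c(Oc3cc(OCc6ccccc6)c(OCc6ccccc6)c(OCc6ccccc6)c3Oc4cc(OCc6ccccc6)c(Oc5cc(OCc6ccccc6)c(OCc6ccccc6)c(OCc6ccccc6)c5)c(OCc6ccccc6)c4)c2)c(O)c1
F11 | step 14 | 2,6-bis(benzyloxy)-4-(4,4,5,5-tetramethyl-1,3,2-dioxaborolan-2-yl)benzaldehyde | O=Cc1c(OCc2ccccc2)cc(B2OC(C)(C)C(C)(C)O2)cc1OCc1ccccc1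
F12 | step 14 | [3,5-bis(benzyloxy)-4-formylphenyl]boronic acid | O=Cc1c(OCc2ccccc2)cc(B(O)O)cc1OCc1ccccc1
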